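**Plan**

- Retrosynthesis: the two prenyl C–C bonds on the CH2 carbon of ring A (the acyl trione) are cut first. Ring A is then cut at the bond between the lactone-derived carbonyl and that CH2, and at the bond between the acyl-bearing carbon and the ester-derived carbonyl. These are two Claisen bonds to 6-methylheptane-2,4-dione.
- Ring B is cut at the spiro-carbon–CH2 bond and at the C–O bond of its methyl carbinol (held as a lactone). This leaves a malonate on an isopropenyl cyclopentane. The malonate–CH2 bond is cut next, and ring C at the bond between its carbinol carbon and the neighbouring ring carbon, back to (S)-6-oxo-3-isopropenylheptanoic acid from (S)-limonene.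
- Forward order: ring C (step 4), ring B together with the lactone bridge (step 9), ring A (steps 10 and 11), the prenyl groups (step 12).
- Stereochemistry: the isopropenyl-bearing carbon comes from (S)-limonene. The other two ring-C centres come from the aldol-lactonisation (cis β-lactone, trans to the isopropenyl group). The spiro carbon and the ring-B carbinol carbon come from the key step.
- Enabling feature: the spiro carbon of rings A and B lies 1,3 to the ring-B methyl carbinol carbon. On the chair of the trans-fused rings B and C, one spiro carbonyl and the carbinol oxygen are both axial on the same face, so they can be bridged as a γ-lactone. This bridge also tells the two spiro carbonyls apart.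

Key step: step 9

Remark: ring A is a freely tautomerising 2-acyl-1,3,5-trione; 16, 18, 19 and 20 are written in the enol form of the target SMILES, and 15 may rest as the hemiketal of its axial hydroxyl.

**Route**

Step 1
Reactants: 1 (S)-limonene
Product: 2 (4S)-limonene 1,2-oxide (mixture of epoxide diastereomers)
Conditions: mCPBA (1.0 equiv), NaHCO3, CH2Cl2, 0 °C
Reagents that add atoms: mCPBA, OOC(=O)c1cccc(Cl)c1
Why: Prilezhaev epoxidation is faster at the trisubstituted ring alkene than at the 1,1-disubstituted isopropenyl group, and the epoxide configuration is lost in step 2, so the diastereomer mixture is harmless.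

Step 2
Reactants: 2 (4S)-limonene 1,2-oxide
Product: 4 (S)-6-oxo-3-(prop-1-en-2-yl)heptanal, via limonene-1,2-diol 3 (not isolated)
Conditions: H5IO6 (1.1 equiv), THF/H2O, 0 °C to rt
Reagents that add atoms: water, O
Why: Acid-promoted epoxide hydrolysis followed by Malaprade glycol cleavage turns both ring carbons into carbonyls without touching the isopropenyl group or the stereocentre.

Step 3
Reactants: 4 (S)-6-oxo-3-(prop-1-en-2-yl)heptanal
Product: 5 (S)-6-oxo-3-(prop-1-en-2-yl)heptanoic acid
Conditions: NaClO2, NaH2PO4, 2-methyl-2-butene, t-BuOH/H2O, rt
Reagents that add atoms: sodium chlorite, [Na+].[O-]Cl=O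
Why: Pinnick oxidation converts the aldehyde into the acid under buffered conditions that leave the ketone and, with the hypochlorite scavenger, the alkene untouched.

Step 4
Reactants: 5 (S)-6-oxo-3-(prop-1-en-2-yl)heptanoic acid
Product: 7 (1R,2S,5S)-5-methyl-2-(prop-1-en-2-yl)-6-oxabicyclo[3.2.0]heptan-7-one, via acyl tosylate 6 (not isolated)
Conditions: TsCl (1.25 equiv), 4-pyrrolidinopyridine (1.0 equiv), LiCl (1.0 equiv), i-Pr2NEt (4 equiv), CH2Cl2 (0.05 M), slow addition of 5, rt
Reagents that add atoms: none
Why: Nucleophile-catalysed aldol-lactonisation of a 6-oxo acid: the acylammonium enolate adds to the ketone and the alkoxide closes the β-lactone, which can only be cis-fused, while allylic 1,3-strain in the enolate turns the isopropenyl group to the face away from the forming bond, so it should end trans to the lactone carbonyl.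

Step 5
Reactants: 7 (1R,2S,5S)-5-methyl-2-(prop-1-en-2-yl)-6-oxabicyclo[3.2.0]heptan-7-one
Product: 8 (1S,2S,3S)-2-(hydroxymethyl)-1-methyl-3-(prop-1-en-2-yl)cyclopentan-1-ol
Conditions: LiAlH4 (1.2 equiv), Et2O, 0 °C; then H2O
Reagents that add atoms: none
Why: Hydride reduction of the β-lactone at its acyl carbon gives the 1,3-diol with all three stereocentres untouched.

Step 6
Reactants: 8 (1S,2S,3S)-2-(hydroxymethyl)-1-methyl-3-(prop-1-en-2-yl)cyclopentan-1-ol
Product: 9 (1S,2R,3S)-2-(iodomethyl)-1-methyl-3-(prop-1-en-2-yl)cyclopentan-1-ol
Conditions: I2, PPh3, imidazole, CH2Cl2, 0 °C to rt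
Reagents that add atoms: iodine, II
Why: Appel-type iodination converts only the primary alcohol, because the tertiary one is too hindered to form the alkoxyphosphonium salt, and no alkoxide is present that could trigger fragmentation.

Step 7
Reactants: 9 (1S,2R,3S)-2-(iodomethyl)-1-methyl-3-(prop-1-en-2-yl)cyclopentan-1-ol
Product: 10 triethyl{[(1S,2R,3S)-2-(iodomethyl)-1-methyl-3-(prop-1-en-2-yl)cyclopentyl]oxy}silane
Conditions: TESOTf, 2,6-lutidine, CH2Cl2, −78 to 0 °C
Reagents that add atoms: triethylsilyl trifluoromethanesulfonate, CC[Si](CC)(CC)OS(=O)(=O)C(F)(F)F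
Why: A silyl triflate with a hindered pyridine base silylates even a tertiary alcohol and leaves the primary iodide and the alkene alone; the ether blocks alkoxide-driven fragmentation and lactonisation in the next steps.

Step 8
Reactants: 10 triethyl{[(1S,2R,3S)-2-(iodomethyl)-1-methyl-3-(prop-1-en-2-yl)cyclopentyl]oxy}silane; 11 dimethyl malonate
Product: 12 dimethyl 2-{[(1R,2S,5S)-2-methyl-5-(prop-1-en-2-yl)-2-(triethylsilyloxy)cyclopentyl]methyl}malonate
Conditions: 11 (3 equiv), NaH (2.5 equiv), DMF/THF, 0 °C; then 10, 70 °C
Reagents that add atoms: none
Why: Malonic ester alkylation (SN2) of the primary iodide in a dipolar aprotic solvent; excess malonate suppresses dialkylation and its low basicity limits elimination at the β-branched carbon.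

Step 9
Reactants: 12 dimethyl 2-{[(1R,2S,5S)-2-methyl-5-(prop-1-en-2-yl)-2-(triethylsilyloxy)cyclopentyl]methyl}malonate
Product: 13 bridged γ-lactone methyl ester of the trans-hydrindane (ring-C triethylsilyl ether)
Conditions: Mn(OAc)2 (0.2 equiv), KOAc (1 M), AcOH, undivided cell, graphite anode, platinum cathode, constant current, 2.2–2.5 F/mol, 60 °C
Reagents that add atoms: none
Why: Mn(OAc)2 is oxidised at the anode to trivalent manganese, which binds the malonate as its enolate (the only enolisable site) and turns it into the electrophilic malonyl radical. The radical closes ring B by 6-endo-trig attack on the unsubstituted CH2 terminus of the isopropenyl group; the closest known reaction type is the Mn(OAc)3 oxidative cyclisation of 4-methylpent-4-enyl malonates to bridged lactones, run with electrochemical turnover of the metal. The resulting tertiary radical is oxidised to the cation (radical–polar crossover), the carbonyl oxygen of the axial ester captures it in a five-membered closure of the lactone ring, and acetate removes the methyl group. The chair transition state keeps both ring-C bonds equatorial, so the trans relationship already present in 12 fixes the chair. Only the axial ester can reach the axial lobe of the cation, which sets the carbinol carbon (oxygen axial, methyl equatorial) and the spiro carbon (lactone carbonyl axial, ester equatorial) together. The step needs 6-endo over 5-exo closure, lactonisation over proton loss and survival of the silyl ether; the 1,1-disubstituted alkene, the nearness of the axial carbonyl and the acetate buffer should secure these, and 13 has no enolisable dicarbonyl C–H left to be oxidised further.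

Step 10
Reactants: 13 bridged γ-lactone methyl ester; 14 6-methylheptane-2,4-dione
Product: 15 ring-opened hydroxy triketone methyl ester
Conditions: 14 (3 equiv), NaH (3 equiv), THF, 0 °C; n-BuLi (3 equiv), 0 °C; then 13, −78 to −20 °C; AcOH, −78 °C; used crude
Reagents that add atoms: none
Why: Claisen acylation of the β-diketone dianion at its methyl terminus: the γ-lactone, locked in the reactive E ester geometry, should be attacked in preference to the open-chain methyl ester on the same carbon, which frees the ring-B carbinol, and excess dianion deprotonates the product and so protects it from a second addition.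

Step 11
Reactants: 15 ring-opened hydroxy triketone methyl ester
Product: 16 spiro 2-isovaleryl-1,3,5-trione with free ring-A CH2 (ring-C triethylsilyl ether)
Conditions: NaH (5 equiv), THF, 0 to 60 °C; then aq HCl to pH 3, 0 °C
Reagents that add atoms: none
Why: Intramolecular Claisen (Dieckmann-type) cyclisation: with the alcohol and both acidic CH2 groups deprotonated, the methyl ester is the only electrophile left, and the carbon between the two distal ketones attacks it in a six-membered closure driven by the stabilised acyl-trione enolate; the spiro centre is not touched.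

Step 12
Reactants: 16 spiro 2-isovaleryl-1,3,5-trione; 17 prenyl bromide (two equivalents enter the product)
Product: 19 triethylsilyl ether of the target, via monoprenyl trione 18 (not isolated)
Conditions: 17 (2.4 equiv), NaOMe (3.5 equiv), MeOH, 0 °C to rt
Reagents that add atoms: none
Why: Twofold C-alkylation of the acyl-trione dianion at its only CH2 with an allylic bromide in a protic solvent, as in lupulone-type gem-diprenylations; no stereocentre is formed because both new groups are the same.

Step 13
Reactants: 19 triethylsilyl ether of the target
Product: 20 CNP0198642.4 (target)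
Conditions: HF·pyridine, pyridine, THF, 0 °C to rt
Reagents that add atoms: none
Why: Fluoride-assisted cleavage of the tertiary silyl ether under buffered conditions that should spare the prenyl groups, both tertiary alcohols and the enolised trione.

**Compound list**

1 | (S)-limonene, (4S)-1-methyl-4-(prop-1-en-2-yl)cyclohex-1-ene | CC1=CC[C@H](CC1)C(C)=C | starting material
2 | (4S)-limonene 1,2-oxide, mixture of epoxide diastereomers | CC12OC1C[C@H](CC2)C(C)=C | intermediate
3 | (4S)-1-methyl-4-(prop-1-en-2-yl)cyclohexane-1,2-diol, not isolated | CC1(O)C(O)C[C@H](CC1)C(C)=C | intermediate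
4 | (S)-6-oxo-3-(prop-1-en-2-yl)heptanal | O=CC[C@H](CCC(C)=O)C(C)=C | intermediate
5 | (S)-6-oxo-3-(prop-1-en-2-yl)heptanoic acid | OC(=O)C[C@H](CCC(C)=O)C(C)=C | intermediate
6 | mixed anhydride of 5 with 4-methylbenzenesulfonic acid (acyl tosylate), not isolated | Cc1ccc(cc1)S(=O)(=O)OC(=O)C[C@H](CCC(C)=O)C(C)=C | intermediate
7 | (1R,2S,5S)-5-methyl-2-(prop-1-en-2-yl)-6-oxabicyclo[3.2.0]heptan-7-one; cis-fused β-lactone, isopropenyl trans to the lactone carbonyl | O=C1[C@@H]2[C@H](CC[C@]2(C)O1)C(C)=C | intermediate
8 | (1S,2S,3S)-2-(hydroxymethyl)-1-methyl-3-(prop-1-en-2-yl)cyclopentan-1-ol | OC[C@@H]1[C@H](CC[C@]1(C)O)C(C)=C | intermediate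
9 | (1S,2R,3S)-2-(iodomethyl)-1-methyl-3-(prop-1-en-2-yl)cyclopentan-1-ol | IC[C@@H]1[C@H](CC[C@]1(C)O)C(C)=C | intermediate
10 | triethyl{[(1S,2R,3S)-2-(iodomethyl)-1-methyl-3-(prop-1-en-2-yl)cyclopentyl]oxy}silane | IC[C@@H]1[C@H](CC[C@]1(C)O[Si](CC)(CC)CC)C(C)=C | intermediate
11 | dimethyl malonate | COC(=O)CC(=O)OC | starting material
12 | dimethyl 2-{[(1R,2S,5S)-2-methyl-5-(prop-1-en-2-yl)-2-(triethylsilyloxy)cyclopentyl]methyl}malonate; CH2 arm trans to isopropenyl and cis to the silyloxy group | COC(=O)C(C[C@@H]1[C@H](CC[C@]1(C)O[Si](CC)(CC)CC)C(C)=C)C(=O)OC | intermediate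
13 | bridged γ-lactone methyl ester: trans-fused rings B and C; the quaternary (future spiro) carbon bears an equatorial CO2Me and an axial carbonyl tied as γ-lactone to the axial oxygen of the ring-B methyl carbinol carbon; ring-C C(CH3)OSiEt3 with oxygen cis to the adjacent ring-B CH2 | O=C1[C@@]2(C[C@@H]3[C@H](CC[C@]3(C)O[Si](CC)(CC)CC)[C@](C)(O1)C2)C(=O)OC | intermediate
14 | 6-methylheptane-2,4-dione | CC(=O)CC(=O)CC(C)C | starting material
15 | hydroxy triketone methyl ester: as 13 with the lactone opened; axial 7-methyl-1,3,5-trioxooctyl chain and equatorial CO2Me on the quaternary carbon, free axial ring-B tertiary alcohol | COC(=O)[C@]1(C[C@@H]2[C@H](CC[C@]2(C)O[Si](CC)(CC)CC)[C@](C)(O)C1)C(=O)CC(=O)CC(=O)CC(C)C | intermediate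
16 | spiro acyl trione: ring A closed, isovaleryl on the carbon next to the ester-derived carbonyl, CH2 next to the lactone-derived carbonyl; ring-C triethylsilyl ether | C1C(=O)[C@@]2(C[C@@H]3[C@H](CC[C@]3(C)O[Si](CC)(CC)CC)[C@](C)(O)C2)C(=O)C(C(=O)CC(C)C)=C1O | intermediate
17 | prenyl bromide, 1-bromo-3-methylbut-2-ene | CC(C)=CCBr | starting material
18 | monoprenyl derivative of 16 at the ring-A CH2 (epimer mixture at that carbon), not isolated | CC(C)=CCC1C(=O)[C@@]2(C[C@@H]3[C@H](CC[C@]3(C)O[Si](CC)(CC)CC)[C@](C)(O)C2)C(=O)C(C(=O)CC(C)C)=C1O | intermediate
19 | triethylsilyl ether of the target at the ring-C tertiary alcohol | CC(C)=CCC1(CC=C(C)C)C(=O)[C@@]2(C[C@@H]3[C@H](CC[C@]3(C)O[Si](CC)(CC)CC)[C@](C)(O)C2)C(=O)C(C(=O)CC(C)C)=C1O | intermediate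
20 | CNP0198642.4 | CC(C)=CCC1(CC=C(C)C)C(=O)[C@@]2(C[C@@H]3[C@H](CC[C@]3(C)O)[C@](C)(O)C2)C(=O)C(C(=O)CC(C)C)=C1O | target

Total steps: 13. Longest linear sequence: 13 steps (1 to 20); 11, 14 and 17 are bought.

**Steps most likely to fail**

Step 10. The dianion may acylate at the open-chain ester instead of the lactone. The adduct may also revert during quench and handling, by attack of the freed axial alkoxide on the new ketone (retro-Claisen). The fallback sets out from 13 and comes back at 16, so it also replaces step 11. SN2 demethylation with LiI in refluxing ethyl acetate, to which the tertiary lactone carbon is inert, would give the lactone acid F1. Oxalyl chloride with pyridine and catalytic DMF would give the acid chloride F2. C-acylation of the magnesium enolate of 14 (MgCl2, pyridine, CH2Cl2) would give the triacylmethane F3, in which the former ester carbonyl is bonded to the central carbon of the diketone. LDA (3 equiv, THF, −78 to 0 °C) would then remove an acetyl methyl proton, and the carbanion would close ring A on the lactone carbonyl in a six-membered Claisen closure that frees the carbinol and gives 16. Here the acid chloride, not a rate difference, decides which carbonyl meets which carbon.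

Step 9. Enolisation of the alkylmalonate at manganese may be slow, so that direct anodic oxidation of the alkene competes. The tertiary cation may lose a proton instead of lactonising, and the silyl ether may be acetolysed in warm acetic acid. The fallback sets out from 12 and comes back at 13 without an oxidant. Bromination of the sodium enolate (NaH, then N-bromosuccinimide, THF, 0 °C) would give the bromomalonate F4. Atom-transfer radical cyclisation (BEt3, air, benzene, rt) would close ring B 6-endo and give the tertiary bromide F5. Warming F5 in acetonitrile would ionise it to the same cation; the axial ester would capture it, and bromide would take off the methyl group to give 13.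

Step 12. O-alkylation of the ambident enolate may compete with C-alkylation, and the second alkylation may stall. The fallback sets out from 16 and comes back at 19. Allylation with allyl methyl carbonate and Pd(PPh3)4 (zerovalent palladium) in THF would give first the monoallyl compound F6 and then the diallyl compound F7, because O-allyl products re-ionise under the catalyst and end on carbon. Cross-metathesis with excess 2-methyl-2-butene (second-generation Grubbs catalyst, RuCl2(H2IMes)(PCy3)(=CHPh), CH2Cl2, 40 °C) would turn both allyl groups into prenyl groups and give 19.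

Further compounds
F1 | step 10 | lactone acid (13 with CO2H in place of CO2Me) | O=C1[C@@]2(C[C@@H]3[C@H](CC[C@]3(C)O[Si](CC)(CC)CC)[C@](C)(O1)C2)C(O)=O
F2 | step 10 | lactone acid chloride | O=C1[C@@]2(C[C@@H]3[C@H](CC[C@]3(C)O[Si](CC)(CC)CC)[C@](C)(O1)C2)C(Cl)=O
F3 | step 10 | triacylmethane: lactone carbonyl compound acylating the central carbon of 14 | O=C1[C@@]2(C[C@@H]3[C@H](CC[C@]3(C)O[Si](CC)(CC)CC)[C@](C)(O1)C2)C(=O)C(C(C)=O)C(=O)CC(C)C
F4 | step 9 | bromomalonate of 12 | COC(=O)C(Br)(C[C@@H]1[C@H](CC[C@]1(C)O[Si](CC)(CC)CC)C(C)=C)C(=O)OC
F5 | step 9 | ring-B tertiary bromide, trans-hydrindane gem-diester (mixture at the C–Br carbon) | COC(=O)C1(C[C@@H]2[C@H](CC[C@]2(C)O[Si](CC)(CC)CC)C(C)(Br)C1)C(=O)OC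
F6 | step 12 | monoallyl derivative of 16 at the ring-A CH2 | C=CCC1C(=O)[C@@]2(C[C@@H]3[C@H](CC[C@]3(C)O[Si](CC)(CC)CC)[C@](C)(O)C2)C(=O)C(C(=O)CC(C)C)=C1O
F7 | step 12 | diallyl derivative of 16 at the ring-A CH2 | C=CCC1(CC=C)C(=O)[C@@]2(C[C@@H]3[C@H](CC[C@]3(C)O[Si](CC)(CC)CC)[C@](C)(O)C2)C(=O)C(C(=O)CC(C)C)=C1O
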